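**Strategy**

The synthesis rests on disconnecting the trans C1-OAc/C6-OH pair to a C1–C6 oxirane and that oxirane to the C1=C6 alkene of a cyclohexa-1,3-diene. The key step exploits the cis relationship between the C6 oxygen and the C5 oxygen on the six-membered ring: the free C5 hydroxyl of a trans-4,5-dioxygenated diene (C4-OTBS, C7-OBz) delivers oxygen from vanadium to its own allylic C1=C6 bond and its own face, closing the epoxide and setting C1 and C6 in one operation. Acetic acid later opens the vinyl epoxide at allylic C1 with inversion. The diene precursor is reached from the commercial bromobenzene cis-dihydrodiol by C4 inversion and Stille hydroxymethylation.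

Key step: step 8

Remark: atoms are numbered as in the target throughout (ring C1 bearing OAc, C2 the vinylic CH, C3 bearing C7, then C4, C5, C6); the temporary C5 silyl ether is chosen as triethylsilyl so that it can be removed beside the C4 tert-butyldimethylsilyl ether, and the hydroxyl distal to bromine in 1 is assumed to silylate first also with this smaller chlorosilane.

**Route**

Step 1
Reactants: 1 (1S,2S)-3-bromocyclohexa-3,5-diene-1,2-diol; 2 chlorotriethylsilane
Product: 3 (1S,6S)-2-bromo-6-(triethylsilyloxy)cyclohexa-2,4-dien-1-ol (cis; silyl ether on the oxygen remote from bromine, the future C5-O)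
Conditions: TESCl (1.05 equiv), imidazole, DMF, −40 °C
Reagents that add atoms: chlorotriethylsilane, CC[Si](Cl)(CC)CC
Why: Regioselective monosilylation of a diol; the hydroxyl next to the C–Br carbon is the more hindered and less nucleophilic one, so the chlorosilane should react at the distal hydroxyl, as is established for bulkier silyl chlorides on halogenated arene cis-dihydrodiols, and no stereocentre is touched.

Step 2
Reactants: 3 (1S,6S)-2-bromo-6-(triethylsilyloxy)cyclohexa-2,4-dien-1-ol; 4 4-nitrobenzoic acid
Product: 5 (1R,6S)-2-bromo-6-(triethylsilyloxy)cyclohexa-2,4-dien-1-yl 4-nitrobenzoate (trans)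
Conditions: PPh3, DIAD, THF, −20 → 0 °C
Reagents that add atoms: 4-nitrobenzoic acid, O=C(O)c1ccc(cc1)[N+](=O)[O-]
Why: Mitsunobu reaction; SN2 displacement of the activated C4 oxygen by the carboxylate inverts C4 and creates the trans C4/C5 arrangement, while the acidic pronucleophile, the low temperature and the electron-withdrawing bromine should hold back ionisation of the dienylic C4–O bond and hence aromatisation.

Step 3
Reactants: 5 (1R,6S)-2-bromo-6-(triethylsilyloxy)cyclohexa-2,4-dien-1-yl 4-nitrobenzoate
Product: 6 (1R,6S)-2-bromo-6-(triethylsilyloxy)cyclohexa-2,4-dien-1-ol (trans)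
Conditions: K2CO3 (0.2 equiv), MeOH, 0 °C
Reagents that add atoms: none
Why: Base-catalysed transesterification (methanolysis) of an activated aryl ester; cleavage occurs at the acyl carbon, so C4 keeps its inverted configuration, and the brief cold treatment should leave the triethylsilyl ether in place.

Step 4
Reactants: 6 (1R,6S)-2-bromo-6-(triethylsilyloxy)cyclohexa-2,4-dien-1-ol; 7 tert-butyldimethylsilyl trifluoromethanesulfonate
Product: 8 tert-butyl{[(1R,6S)-2-bromo-6-(triethylsilyloxy)cyclohexa-2,4-dien-1-yl]oxy}dimethylsilane (trans; C4-OTBS, C5-OTES)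
Conditions: TBSOTf, 2,6-lutidine, CH2Cl2, −78 → 0 °C
Reagents that add atoms: tert-butyldimethylsilyl trifluoromethanesulfonate, CC(C)(C)[Si](C)(C)OS(=O)(=O)C(F)(F)F
Why: Silyl ether formation; the reactive silyl triflate with a hindered pyridine base should cap the crowded C4 hydroxyl at low temperature without acid that could harm the diene, and only the O–H bond reacts.

Step 5
Reactants: 8 tert-butyl{[(1R,6S)-2-bromo-6-(triethylsilyloxy)cyclohexa-2,4-dien-1-yl]oxy}dimethylsilane; 9 (tributylstannyl)methanol
Product: 10 [(5S,6S)-6-(tert-butyldimethylsilyloxy)-5-(triethylsilyloxy)cyclohexa-1,3-dien-1-yl]methanol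
Conditions: Pd(PPh3)4 (5 mol %), 1,4-dioxane (degassed), 90 °C
Reagents that add atoms: (tributylstannyl)methanol, OC[Sn](CCCC)(CCCC)CCCC
Why: Stille cross-coupling; oxidative addition of zerovalent palladium into the vinylic C3–Br bond, transfer of the hydroxymethyl group from tin and reductive elimination should form the C3–C7 bond under neutral conditions that leave both silyl ethers and both stereocentres untouched.

Step 6
Reactants: 10 [(5S,6S)-6-(tert-butyldimethylsilyloxy)-5-(triethylsilyloxy)cyclohexa-1,3-dien-1-yl]methanol; 11 benzoyl chloride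
Product: 12 [(5S,6S)-6-(tert-butyldimethylsilyloxy)-5-(triethylsilyloxy)cyclohexa-1,3-dien-1-yl]methyl benzoate
Conditions: BzCl, pyridine, CH2Cl2, 0 °C
Reagents that add atoms: benzoyl chloride, O=C(Cl)c1ccccc1
Why: Acylation of a primary allylic alcohol with an acid chloride; C7-OH is the only free hydroxyl, so the ester should form cleanly and no stereocentre is involved.

Step 7
Reactants: 12 [(5S,6S)-6-(tert-butyldimethylsilyloxy)-5-(triethylsilyloxy)cyclohexa-1,3-dien-1-yl]methyl benzoate
Product: 13 [(5S,6S)-6-(tert-butyldimethylsilyloxy)-5-hydroxycyclohexa-1,3-dien-1-yl]methyl benzoate (trans; C5-OH free, C4-OTBS)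
Conditions: PPTS (0.1 equiv), MeOH/CH2Cl2, 0 °C → rt
Reagents that add atoms: none
Why: Chemoselective acid-catalysed solvolysis of a silyl ether; a triethylsilyl ether is cleaved much faster than a tert-butyldimethylsilyl ether under weak acid, so only C5-OH should be released, with both stereocentres unchanged and acidity too low to dehydrate the dienol.

Step 8
Reactants: 13 [(5S,6S)-6-(tert-butyldimethylsilyloxy)-5-hydroxycyclohexa-1,3-dien-1-yl]methyl benzoate; 14 tert-butyl hydroperoxide
Product: 15 [(1S,4S,5S,6R)-4-(tert-butyldimethylsilyloxy)-5-hydroxy-7-oxabicyclo[4.1.0]hept-2-en-3-yl]methyl benzoate (C1–C6 epoxide cis to C5-OH, trans to C4-OTBS)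
Conditions: VO(acac)2 (5 mol %), TBHP (1.5 equiv, in decane), CH2Cl2, 0 °C → rt
Reagents that add atoms: tert-butyl hydroperoxide, CC(C)(C)OO
Why: TBHP oxidises VO(acac)2 to a pentavalent vanadium species that binds the C5 hydroxyl as an alkoxide together with the alkyl peroxide, and the activated peroxide oxygen is then passed in a concerted step to the C1=C6 alkene held next to the metal. The closest known reaction type is the vanadium-catalysed hydroxyl-directed syn epoxidation of cyclic allylic alcohols such as cyclohex-2-enols. The oxirane is closed by a concerted [2+1] oxygen-atom transfer across C1=C6, both C–O bonds forming in the same event, not by a stepwise exo or endo cyclisation. The new stereocentres C1 and C6 are controlled by the existing C5 carbinol centre through the vanadium tether, so the epoxide oxygen should lie cis to C5-OH. The step needs site selectivity for C1=C6 over the trisubstituted C2=C3 alkene, face selectivity, and epoxidation in preference to oxidation of the carbinol; C5-OH is allylic only to C1=C6, the C4 and C7 oxygens are capped as silyl ether and benzoate so no hydroxyl can steer the metal to C2=C3, and the trans C4/C5 substituents, turning away from the C3 side chain, should place C5-OH pseudoaxial over the C1=C6 π face.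

Step 9
Reactants: 15 [(1S,4S,5S,6R)-4-(tert-butyldimethylsilyloxy)-5-hydroxy-7-oxabicyclo[4.1.0]hept-2-en-3-yl]methyl benzoate; 11 benzoyl chloride
Product: 16 [(1S,4S,5S,6S)-5-(benzoyloxy)-4-(tert-butyldimethylsilyloxy)-7-oxabicyclo[4.1.0]hept-2-en-3-yl]methyl benzoate (same spatial arrangement as 15)
Conditions: BzCl, pyridine, DMAP (cat.), CH2Cl2, 0 °C → rt
Reagents that add atoms: benzoyl chloride, O=C(Cl)c1ccccc1
Why: Nucleophile-catalysed acylation of a secondary alcohol; only the O–H bond of C5-OH reacts, so the configuration is retained, and the cold basic medium should leave the vinyl epoxide closed.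

Step 10
Reactants: 16 [(1S,4S,5S,6S)-5-(benzoyloxy)-4-(tert-butyldimethylsilyloxy)-7-oxabicyclo[4.1.0]hept-2-en-3-yl]methyl benzoate; 17 acetic acid
Product: 18 [(3R,4S,5S,6S)-3-acetoxy-5-(benzoyloxy)-6-(tert-butyldimethylsilyloxy)-4-hydroxycyclohex-1-en-1-yl]methyl benzoate (C1-OAc trans to C6-OH; C6-OH cis to C5-OBz)
Conditions: AcOH (solvent), NaOAc, 40–50 °C
Reagents that add atoms: acetic acid, CC(=O)O
Why: Acid-assisted SN2 opening of a vinyl epoxide by a carboxylic acid; acetate should attack the allylic epoxide carbon C1 anti to the departing oxygen, which inverts C1 and leaves C6-OH with its configuration, while attack at C6 is disfavoured by the electron-withdrawing C5 benzoate next to it and SN2′ attack at C3 by its full substitution.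

Step 11
Reactants: 18 [(3R,4S,5S,6S)-3-acetoxy-5-(benzoyloxy)-6-(tert-butyldimethylsilyloxy)-4-hydroxycyclohex-1-en-1-yl]methyl benzoate
Product: 19 [(3R,4S,5R,6S)-3-acetoxy-5-(benzoyloxy)-4,6-dihydroxycyclohex-1-en-1-yl]methyl benzoate (target)
Conditions: HF·pyridine, pyridine, THF, 0 °C → rt
Reagents that add atoms: none
Why: Fluoride-mediated desilylation; the weakly acidic fluoride source cleaves only the Si–O bond at C4, so no stereocentre changes and the acetate and the two benzoates should neither cleave nor migrate.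

**Compound list**

1 | (1S,2S)-3-bromocyclohexa-3,5-diene-1,2-diol (cis-diol) | O[C@@H]1C(Br)=CC=C[C@@H]1O | starting material
2 | chlorotriethylsilane | CC[Si](Cl)(CC)CC | starting material
3 | (1S,6S)-2-bromo-6-(triethylsilyloxy)cyclohexa-2,4-dien-1-ol (cis) | CC[Si](CC)(CC)O[C@H]1C=CC=C(Br)[C@H]1O | intermediate
4 | 4-nitrobenzoic acid | O=C(O)c1ccc(cc1)[N+](=O)[O-] | starting material
5 | (1R,6S)-2-bromo-6-(triethylsilyloxy)cyclohexa-2,4-dien-1-yl 4-nitrobenzoate (trans) | CC[Si](CC)(CC)O[C@H]1C=CC=C(Br)[C@@H]1OC(=O)c1ccc(cc1)[N+](=O)[O-] | intermediate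
6 | (1R,6S)-2-bromo-6-(triethylsilyloxy)cyclohexa-2,4-dien-1-ol (trans) | CC[Si](CC)(CC)O[C@H]1C=CC=C(Br)[C@@H]1O | intermediate
7 | tert-butyldimethylsilyl trifluoromethanesulfonate | CC(C)(C)[Si](C)(C)OS(=O)(=O)C(F)(F)F | starting material
8 | tert-butyl{[(1R,6S)-2-bromo-6-(triethylsilyloxy)cyclohexa-2,4-dien-1-yl]oxy}dimethylsilane (trans) | CC[Si](CC)(CC)O[C@H]1C=CC=C(Br)[C@@H]1O[Si](C)(C)C(C)(C)C | intermediate
9 | (tributylstannyl)methanol | OC[Sn](CCCC)(CCCC)CCCC | starting material
10 | [(5S,6S)-6-(tert-butyldimethylsilyloxy)-5-(triethylsilyloxy)cyclohexa-1,3-dien-1-yl]methanol | CC[Si](CC)(CC)O[C@H]1C=CC=C(CO)[C@@H]1O[Si](C)(C)C(C)(C)C | intermediate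
11 | benzoyl chloride | O=C(Cl)c1ccccc1 | starting material
12 | [(5S,6S)-6-(tert-butyldimethylsilyloxy)-5-(triethylsilyloxy)cyclohexa-1,3-dien-1-yl]methyl benzoate | CC[Si](CC)(CC)O[C@H]1C=CC=C(COC(=O)c2ccccc2)[C@@H]1O[Si](C)(C)C(C)(C)C | intermediate
13 | [(5S,6S)-6-(tert-butyldimethylsilyloxy)-5-hydroxycyclohexa-1,3-dien-1-yl]methyl benzoate (trans) | O[C@H]1C=CC=C(COC(=O)c2ccccc2)[C@@H]1O[Si](C)(C)C(C)(C)C | intermediate
14 | tert-butyl hydroperoxide | CC(C)(C)OO | starting material
15 | [(1S,4S,5S,6R)-4-(tert-butyldimethylsilyloxy)-5-hydroxy-7-oxabicyclo[4.1.0]hept-2-en-3-yl]methyl benzoate (epoxide cis to C5-OH) | O[C@H]1[C@H]2O[C@H]2C=C(COC(=O)c2ccccc2)[C@@H]1O[Si](C)(C)C(C)(C)C | intermediate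
16 | [(1S,4S,5S,6S)-5-(benzoyloxy)-4-(tert-butyldimethylsilyloxy)-7-oxabicyclo[4.1.0]hept-2-en-3-yl]methyl benzoate | O=C(O[C@H]1[C@H]2O[C@H]2C=C(COC(=O)c2ccccc2)[C@@H]1O[Si](C)(C)C(C)(C)C)c1ccccc1 | intermediate
17 | acetic acid | CC(=O)O | starting material
18 | [(3R,4S,5S,6S)-3-acetoxy-5-(benzoyloxy)-6-(tert-butyldimethylsilyloxy)-4-hydroxycyclohex-1-en-1-yl]methyl benzoate | CC(=O)O[C@@H]1C=C(COC(=O)c2ccccc2)[C@H](O[Si](C)(C)C(C)(C)C)[C@@H](OC(=O)c2ccccc2)[C@H]1O | intermediate
19 | [(3R,4S,5R,6S)-3-acetoxy-5-(benzoyloxy)-4,6-dihydroxycyclohex-1-en-1-yl]methyl benzoate | CC(=O)O[C@@H]1C=C(COC(=O)c2ccccc2)[C@H](O)[C@@H](OC(=O)c2ccccc2)[C@H]1O | target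

**Step count and risks**

Total step count: 11. Longest linear sequence: 11 steps (from 1 to 19).

Steps most likely to fail:

Step 8 (key step). Site or face control may be incomplete, the dienylic carbinol may be oxidised with ensuing aromatisation, or the vinyl epoxide may open on the Lewis-acidic metal as it forms. The fallback is an iodocarbonate relay setting out from 13. Boc2O/DMAP should give the C5 tert-butyl carbonate F1. IBr in toluene at −78 °C should close the carbonate carbonyl oxygen onto C6, anti to an iodonium ion on C1=C6, giving the cis-fused iodo cyclic carbonate F2 with iodine on C1 trans to C6-O. K2CO3/MeOH should remove the carbonate and the C7 benzoate, and the C6 alkoxide should displace iodide from C1 to give the same syn epoxide as the epoxy diol F3. Dibenzoylation with BzCl/pyridine comes back to the route at 16.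

Step 2. Elimination of the activated C4 oxygen (aromatisation to an aryl silyl ether) or SN2′ attack may outrun direct displacement. The fallback sets out from 3 and inverts C4 on a ring that cannot aromatise. Diimide (potassium azodicarboxylate, AcOH, MeOH, 0 °C) should reduce only the disubstituted C1=C6 alkene to give the cyclohexenol F4. The Mitsunobu reaction with 4-nitrobenzoic acid should then give the inverted ester F5. Allylic bromination at C1 (NBS, AIBN, PhCF3, 80 °C) should give the allylic bromide F6 as a mixture of C1 epimers, and dehydrobromination with DBU restores the C1=C6 alkene, coming back to the route at 5.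

Step 10. Acetate may attack the far end of the allyl system (1,4-opening at C3), configuration may be partly lost through an allyl cation, or an acyl group may migrate during prolonged warming in acid. The fallback sets out from 16 and introduces the oxygen nucleophile and the acetyl group separately. Brief acid-catalysed hydrolysis (cat. HClO4, THF/H2O, 0 °C) should open the epoxide at C1 with water to the trans C1,C6-diol F7. Selective acetylation of the less hindered allylic C1 hydroxyl (AcCl, 2,4,6-collidine, CH2Cl2, −78 °C) comes back to the route at 18.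

**Further compounds**

F1 | step 8 | [(5S,6S)-5-(tert-butoxycarbonyloxy)-6-(tert-butyldimethylsilyloxy)cyclohexa-1,3-dien-1-yl]methyl benzoate | CC(C)(C)OC(=O)O[C@H]1C=CC=C(COC(=O)c2ccccc2)[C@@H]1O[Si](C)(C)C(C)(C)C
F2 | step 8 | [4-(tert-butyldimethylsilyloxy)-7-iodo-2-oxo-3a,4,7,7a-tetrahydro-1,3-benzodioxol-5-yl]methyl benzoate (cis-fused carbonate on C5-O/C6-O, iodine on C1 trans to C6-O) | O=C1O[C@H]2[C@@H](O1)[C@H](I)C=C(COC(=O)c1ccccc1)[C@@H]2O[Si](C)(C)C(C)(C)C
F3 | step 8 | [(1S,4S,5S,6R)-4-(tert-butyldimethylsilyloxy)-5-hydroxy-7-oxabicyclo[4.1.0]hept-2-en-3-yl]methanol | O[C@H]1[C@H]2O[C@H]2C=C(CO)[C@@H]1O[Si](C)(C)C(C)(C)C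
F4 | step 2 | (1S,6S)-2-bromo-6-(triethylsilyloxy)cyclohex-2-en-1-ol | CC[Si](CC)(CC)O[C@H]1CCC=C(Br)[C@H]1O
F5 | step 2 | (1R,6S)-2-bromo-6-(triethylsilyloxy)cyclohex-2-en-1-yl 4-nitrobenzoate | CC[Si](CC)(CC)O[C@H]1CCC=C(Br)[C@@H]1OC(=O)c1ccc(cc1)[N+](=O)[O-]
F6 | step 2 | (1R,6S)-2,4-dibromo-6-(triethylsilyloxy)cyclohex-2-en-1-yl 4-nitrobenzoate (mixture of epimers at the new C–Br carbon) | CC[Si](CC)(CC)O[C@H]1CC(Br)C=C(Br)[C@@H]1OC(=O)c1ccc(cc1)[N+](=O)[O-]
F7 | step 10 | [(3R,4S,5S,6S)-5-(benzoyloxy)-6-(tert-butyldimethylsilyloxy)-3,4-dihydroxycyclohex-1-en-1-yl]methyl benzoate | O[C@@H]1C=C(COC(=O)c2ccccc2)[C@H](O[Si](C)(C)C(C)(C)C)[C@@H](OC(=O)c2ccccc2)[C@H]1O
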